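The dihydrofuran ring is cut at C3–C3a and O1–C2. This exposes the arene as a resorcinol whose carbon between the two oxygens (C3a, flanked by C4–O and C7a–O) acts as a carbanion, and the side chain as nerol carrying a primary leaving group at C1 next to a Sharpless 2,3-epoxide. In the key step a 2-lithiated resorcinol dianion attacks the epoxy triflate at CH2, and one of its two homotopic phenoxides then opens the epoxide. Both ring bonds and both stereocentres (inversion at C2, retention at the carbinol) thus arise in one flask. The remaining phenol then directs the acyl carbon to C5, and an aldol condensation completes the chalcone.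

Key step: step 3

Remark: compound 9 is carried as a mixture of epimers at its 1-hydroxyethyl carbon; step 6 turns that carbon into the ketone carbon. Benzofuran numbering (O1, C2, C3, C3a, C4 … C7a) is used throughout.

Step 1
Reactants: 1 nerol, (2Z)-3,7-dimethylocta-2,6-dien-1-ol
Product: 2 [(2R,3S)-3-methyl-3-(4-methylpent-3-en-1-yl)oxiran-2-yl]methanol
Conditions: Ti(OiPr)4 (10 mol %), diisopropyl D-(−)-tartrate (12 mol %), t-BuOOH, 4 Å MS, CH2Cl2, −20 °C
Reagents that add atoms: tert-butyl hydroperoxide, CC(C)(C)OO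
Why: Sharpless asymmetric epoxidation, in which the titanium tartrate complex binds the allylic hydroxyl so that only the 2,3-alkene reacts, and the D-(−)-tartrate delivers oxygen to one face of the Z-alkene, setting C2 as R and C3 as S.

Step 2
Reactants: 2 [(2R,3S)-3-methyl-3-(4-methylpent-3-en-1-yl)oxiran-2-yl]methanol
Product: 3 [(2R,3S)-3-methyl-3-(4-methylpent-3-en-1-yl)oxiran-2-yl]methyl trifluoromethanesulfonate
Conditions: Tf2O, 2,6-lutidine, CH2Cl2, −78 °C; cold filtration through silica, used at once
Reagents that add atoms: trifluoromethanesulfonic anhydride, O=S(=O)(OS(=O)(=O)C(F)(F)F)C(F)(F)F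
Why: Sulfonylation of the primary alcohol at low temperature, the standard activation of 2,3-epoxy alcohols, which leaves the epoxide and its two stereocentres untouched.

Step 3
Reactants: 3 [(2R,3S)-3-methyl-3-(4-methylpent-3-en-1-yl)oxiran-2-yl]methyl trifluoromethanesulfonate; 4 2-bromoresorcinol (2-bromobenzene-1,3-diol)
Product: 7 (2S)-2-[(2S)-2-hydroxy-6-methylhept-5-en-2-yl]-2,3-dihydro-1-benzofuran-4-ol, via trilithio resorcinolate 5 (not isolated), via epoxy bis-phenoxide 6 (not isolated)
Conditions: 4 (1.3 equiv), n-BuLi (2.0 equiv to 4), THF, −78 → 0 °C; t-BuLi (2.1 equiv to 4), −78 °C; 3, −78 → 0 °C; DMPU, 50 °C; aq NH4Cl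
Reagents that add atoms: none
Why: Bromine–lithium exchange on the dilithium salt of 4 gives the aryllithium 5, whose carbanion at the carbon between the two oxygens displaces the primary triflate of 3 by SN2 (bond C3–C3a), and on warming one ortho phenoxide of 6 attacks the neighbouring epoxide carbon (bond O1–C2) and releases the tertiary alkoxide that becomes the side-chain hydroxyl. The closest known reaction types are the displacement of 2,3-epoxy triflates by organolithium reagents and the base-mediated cyclization of ortho-(2,3-epoxyalkyl)phenols to 2-(1-hydroxyalkyl)-2,3-dihydrobenzofurans, here joined into a formal (3+2) annulation of a C,O-dinucleophile with a 1,2-dielectrophile. The dihydrofuran ring closes in the 5-exo-tet mode. C2 arises by SN2 inversion at the R-configured epoxide carbon and so becomes S, while the carbinol carbon keeps its C–O bond and its S configuration, so both stereocentres are dictated by the Sharpless epoxide of step 1. Carbon before oxygen alkylation is secured by the far higher nucleophilicity of the aryl–lithium bond at −78 °C and by the triflate being much more reactive than the trisubstituted epoxide, 5-exo over 6-endo opening by the basic medium that directs attack to the less substituted epoxide carbon, and the site of closure by the two phenoxides being homotopic.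

Step 4
Reactants: 7 (2S)-2-[(2S)-2-hydroxy-6-methylhept-5-en-2-yl]-2,3-dihydro-1-benzofuran-4-ol
Product: 8 (2S)-4-hydroxy-2-[(2S)-2-hydroxy-6-methylhept-5-en-2-yl]-2,3-dihydro-1-benzofuran-5-carbaldehyde
Conditions: MgCl2, Et3N, paraformaldehyde, MeCN, 80 °C; cold 1 M HCl work-up
Reagents that add atoms: paraformaldehyde (as formaldehyde), C=O
Why: Magnesium-mediated ortho-formylation of phenols (Casnati–Skattebøl), in which the magnesium phenoxide delivers formaldehyde only to the free ortho carbon C5 (the other ortho carbon, C3a, is substituted) and hydride transfer to a second formaldehyde gives the aldehyde; no stereocentre is touched.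

Step 5
Reactants: 8 (2S)-4-hydroxy-2-[(2S)-2-hydroxy-6-methylhept-5-en-2-yl]-2,3-dihydro-1-benzofuran-5-carbaldehyde
Product: 9 (2S)-5-(1-hydroxyethyl)-2-[(2S)-2-hydroxy-6-methylhept-5-en-2-yl]-2,3-dihydro-1-benzofuran-4-ol (epimers at the 1-hydroxyethyl carbon)
Conditions: MeMgBr (3.5 equiv), THF, 0 → 23 °C; aq NH4Cl
Reagents that add atoms: methylmagnesium bromide, C[Mg]Br
Why: Grignard addition to the aldehyde after deprotonation of the two hydroxyls; the new carbinol carbon forms without control, which does not matter because step 6 makes it the ketone carbon.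

Step 6
Reactants: 9 (2S)-5-(1-hydroxyethyl)-2-[(2S)-2-hydroxy-6-methylhept-5-en-2-yl]-2,3-dihydro-1-benzofuran-4-ol
Product: 10 1-[(2S)-4-hydroxy-2-[(2S)-2-hydroxy-6-methylhept-5-en-2-yl]-2,3-dihydro-1-benzofuran-5-yl]ethan-1-one
Conditions: activated MnO2 (excess), CH2Cl2, 23 °C
Reagents that add atoms: none
Why: Selective oxidation of the benzylic alcohol with MnO2; the tertiary alcohol cannot be oxidized and the isolated trisubstituted alkene is inert.

Step 7
Reactants: 10 1-[(2S)-4-hydroxy-2-[(2S)-2-hydroxy-6-methylhept-5-en-2-yl]-2,3-dihydro-1-benzofuran-5-yl]ethan-1-one; 11 4-hydroxybenzaldehyde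
Product: 12 (E)-1-[(2S)-4-hydroxy-2-[(2S)-2-hydroxy-6-methylhept-5-en-2-yl]-2,3-dihydro-1-benzofuran-5-yl]-3-(4-hydroxyphenyl)prop-2-en-1-one
Conditions: KOH (50 % aq, excess), EtOH, 23 → 40 °C; then 1 M HCl to pH 5, 0 °C
Reagents that add atoms: none
Why: Claisen–Schmidt aldol condensation, whose E1cB dehydration should give the conjugated E-enone; the two stereocentres bear no acidic hydrogen and should survive the base.

Compound list

1 | nerol, (2Z)-3,7-dimethylocta-2,6-dien-1-ol | CC(C)=CCC/C(C)=C\CO | starting material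
2 | [(2R,3S)-3-methyl-3-(4-methylpent-3-en-1-yl)oxiran-2-yl]methanol | CC(C)=CCC[C@]1(C)O[C@@H]1CO | intermediate
3 | [(2R,3S)-3-methyl-3-(4-methylpent-3-en-1-yl)oxiran-2-yl]methyl trifluoromethanesulfonate | CC(C)=CCC[C@]1(C)O[C@@H]1COS(=O)(=O)C(F)(F)F | intermediate
4 | 2-bromoresorcinol (2-bromobenzene-1,3-diol) | Oc1cccc(O)c1Br | starting material
5 | trilithio resorcinolate (dilithium 2-lithiobenzene-1,3-diolate) | [Li]Oc1cccc(O[Li])c1[Li] | intermediate
6 | epoxy bis-phenoxide (dilithium 2-{[(2R,3S)-3-methyl-3-(4-methylpent-3-en-1-yl)oxiran-2-yl]methyl}benzene-1,3-diolate) | CC(C)=CCC[C@]1(C)O[C@@H]1Cc1c(O[Li])cccc1O[Li] | intermediate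
7 | (2S)-2-[(2S)-2-hydroxy-6-methylhept-5-en-2-yl]-2,3-dihydro-1-benzofuran-4-ol | CC(C)=CCC[C@](C)(O)[C@@H]1Cc2c(cccc2O)O1 | intermediate
8 | (2S)-4-hydroxy-2-[(2S)-2-hydroxy-6-methylhept-5-en-2-yl]-2,3-dihydro-1-benzofuran-5-carbaldehyde | CC(C)=CCC[C@](C)(O)[C@@H]1Cc2c(ccc(C=O)c2O)O1 | intermediate
9 | (2S)-5-(1-hydroxyethyl)-2-[(2S)-2-hydroxy-6-methylhept-5-en-2-yl]-2,3-dihydro-1-benzofuran-4-ol (epimers at the 1-hydroxyethyl carbon) | CC(C)=CCC[C@](C)(O)[C@@H]1Cc2c(ccc(C(C)O)c2O)O1 | intermediate
10 | 1-[(2S)-4-hydroxy-2-[(2S)-2-hydroxy-6-methylhept-5-en-2-yl]-2,3-dihydro-1-benzofuran-5-yl]ethan-1-one | CC(C)=CCC[C@](C)(O)[C@@H]1Cc2c(ccc(C(C)=O)c2O)O1 | intermediate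
11 | 4-hydroxybenzaldehyde | O=Cc1ccc(O)cc1 | starting material
12 | (E)-1-[(2S)-4-hydroxy-2-[(2S)-2-hydroxy-6-methylhept-5-en-2-yl]-2,3-dihydro-1-benzofuran-5-yl]-3-(4-hydroxyphenyl)prop-2-en-1-one | CC(C)=CCC[C@](C)(O)[C@@H]1Cc2c(ccc(C(=O)/C=C/c3ccc(O)cc3)c2O)O1 | target

Total step count: 7. Longest linear sequence: 7 steps (1 → 2 → 3 → 7 → 8 → 9 → 10 → 12); 4 and 11 are bought.

Steps most likely to fail

Step 3. The trilithio species may aggregate or fall out of solution, so that the carbon alkylation becomes slow and oxygen alkylation or decay of the triflate takes over; closure of the lithium phenoxide onto the hindered epoxide may also stall. The fallback sets out from 4 and 3 and returns at 7. Compound 4 would be silylated (TBSCl, imidazole, DMF) to 2-bromo-1,3-bis(tert-butyldimethylsilyloxy)benzene F1. Bromine–lithium exchange (t-BuLi, Et2O, −78 °C, kept cold so that silyl migration from oxygen to carbon does not set in) and addition of 3 would give (2R,3S)-2-[2,6-bis(tert-butyldimethylsilyloxy)benzyl]-3-methyl-3-(4-methylpent-3-en-1-yl)oxirane F2, which is isolated. TBAF in THF would then free the phenoxides, one of which closes the ring to 7. The two ring bonds are then made in two separate operations by a monoanionic, soluble aryllithium.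

Step 4. The formylation may stall if the magnesium is tied up by the tertiary alkoxide, or formaldehyde may add more than once to the electron-rich ring. The fallback sets out from 7 and returns at 10, bypassing 8 and 9. The phenol would be protected (MOMCl, i-Pr2NEt, CH2Cl2) as (2S)-2-[(2S)-4-(methoxymethoxy)-2,3-dihydro-1-benzofuran-2-yl]-6-methylhept-5-en-2-ol F3. Directed ortho-lithiation next to the acetal oxygen at C5 (n-BuLi, 2.2 equiv, TMEDA, THF, −20 °C) and acylation with N-methoxy-N-methylacetamide would give 1-[(2S)-2-[(2S)-2-hydroxy-6-methylhept-5-en-2-yl]-4-(methoxymethoxy)-2,3-dihydro-1-benzofuran-5-yl]ethan-1-one F4. Chelation-assisted cleavage of the acetal ortho to the ketone (MgBr2·OEt2, Et2O, 23 °C) would then give 10.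

Step 7. The aldehyde is deactivated as its phenoxide, so condensation may be slow, and the 2'-hydroxychalcone may close to the flavanone during long exposure to base. The fallback sets out from 10 and returns at 12. Condensation of 10 with commercial 4-(allyloxy)benzaldehyde (KOH, EtOH, 23 °C) would give (E)-1-[(2S)-4-hydroxy-2-[(2S)-2-hydroxy-6-methylhept-5-en-2-yl]-2,3-dihydro-1-benzofuran-5-yl]-3-[4-(prop-2-en-1-yloxy)phenyl]prop-2-en-1-one F5. The allyl ether would then be removed with Pd(PPh3)4, K2CO3, MeOH at 23 °C, which spares the enone and the isolated alkene, to give 12.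

Further compounds

F1 | step 3 | 2-bromo-1,3-bis(tert-butyldimethylsilyloxy)benzene | CC(C)(C)[Si](C)(C)Oc1cccc(O[Si](C)(C)C(C)(C)C)c1Br
F2 | step 3 | (2R,3S)-2-[2,6-bis(tert-butyldimethylsilyloxy)benzyl]-3-methyl-3-(4-methylpent-3-en-1-yl)oxirane | CC(C)=CCC[C@]1(C)O[C@@H]1Cc1c(O[Si](C)(C)C(C)(C)C)cccc1O[Si](C)(C)C(C)(C)C
F3 | step 4 | (2S)-2-[(2S)-4-(methoxymethoxy)-2,3-dihydro-1-benzofuran-2-yl]-6-methylhept-5-en-2-ol | CC(C)=CCC[C@](C)(O)[C@@H]1Cc2c(cccc2OCOC)O1
F4 | step 4 | 1-[(2S)-2-[(2S)-2-hydroxy-6-methylhept-5-en-2-yl]-4-(methoxymethoxy)-2,3-dihydro-1-benzofuran-5-yl]ethan-1-one | CC(C)=CCC[C@](C)(O)[C@@H]1Cc2c(ccc(C(C)=O)c2OCOC)O1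
F5 | step 7 | (E)-1-[(2S)-4-hydroxy-2-[(2S)-2-hydroxy-6-methylhept-5-en-2-yl]-2,3-dihydro-1-benzofuran-5-yl]-3-[4-(prop-2-en-1-yloxy)phenyl]prop-2-en-1-one | CC(C)=CCC[C@](C)(O)[C@@H]1Cc2c(ccc(C(=O)/C=C/c3ccc(OCC=C)cc3)c2O)O1
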